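Do not read the mean residence time of a stirred tank as a batch time: delta and the closed north-west run share a charge and 25 min, yet they do not end alike.

| setting | north-west | south-east | east | epsilon | delta | alpha |
|---|---|---|---|---|---|---|
| starting material | 1 M | 0.67 M | 1.5 M | 1.0 M (fed, over 12.5 min) | 1.0 M | 1.0 M |
| target | 0.050 M | 0.050 M | 0.050 M | 0.0500 M | 0.0500 M | 0.0500 M |
| protic impurity | 0.050 M | 0.050 M | 0.050 M | 0.0500 M | 0.0500 M | 0.0500 M |
| remark | run made earlier | run made earlier | run made earlier | all but starting material at the start; starting material goes in evenly over 12.5 min, the run ends at 25 min | one stirred flow tank at steady state, fed with the mixture as stated, mean residence time 25 min | everything together in a closed stirred flask, run for 25 min |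
| time |  |  |  | 25 min |  | 25 min |

- north-west (time / min: target / %, isomer of the product / %, starting material / %): 4.00: 42, 61, 0; 8.00: 22, 79, 0; 10.0: 16, 83, 0; 15.0: 10, 91, 0; 20.0: 10, 90, 1; 25.0: 8, 92, 2
- south-east (time / min: target / %, isomer of the product / %, starting material / %): 1.33: 76, 26, 0; 2.00: 63, 36, 3; 3.00: 53, 50, 0; 4.00: 44, 60, 1; 6.00: 26, 74, 0; 10.0: 18, 87, 1; 15.0: 10, 94, 0
- east (time / min: target / %, isomer of the product / %, starting material / %): 1.33: 76, 26, 0; 2.00: 65, 36, 2; 3.00: 52, 47, 0; 4.00: 43, 54, 0; 6.00: 30, 76, 3; 10.0: 19, 85, 0; 15.0: 10, 89, 1

(readings scatter by 2 percentage points)

- the stated concentrations are those of everything mixed, before any reaction; amounts are the same in each set-up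
- the earlier runs were read with a standard deviation of 2 percentage points
- the feed brings no volume worth counting
- the earlier runs were made in a closed, stirred flask

1. the set-up with the highest share of target in all that became target or isomer of the product, at the outlet or at the end ("none" if the first two lie within 2 percentage points) (epsilon / delta / alpha / none)
2. share of target in all that became target or isomer of the product, at the outlet or at the end, epsilon
3. share of target in all that became target or isomer of the product, at the outlet or at the end, delta
4. share of target in all that became target or isomer of the product, at the outlet or at the end, alpha

Read the simulated runs first. Starting material stands at 0% by the first reading of the south-east run, and target reads 76% there at 0.67 M and 76% in the east run at 1.5 M. Because these percentages match across the change of charge, treat the fall of target as first order in target. Take the last north-west reading, 8% target, as the floor; target and isomer of the product sum there to 100%, so percent of target serves as the share asked. The excess over that floor reads 34 percentage points at 4.00 min and 8 points at 10.0 min, which gives a relaxation rate of 0.241 min⁻¹.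

Now count turnovers, the relaxation rate times the time a portion stays: 6.03 for 25 min. In the closed flask every portion lives through these turnovers, and because the relaxation time is shorter than the run, the excess shrinks to 0.241% of itself and the flask ends at the floor, under thermodynamic control. In the tank, portions of every age leave together, so the excess is divided by one plus the turnovers, which holds delta under kinetic control. I reckon 21.1% for delta, well above the floor. Average the fed portions of epsilon, aged from 12.5 min to 25 min, and I get 9.42%; for alpha I get 8.22%.

The forecast, a little above my figures, gives 10.2% for epsilon, 22% for delta and 8.8% for alpha, names delta best, and says “the tank keeps young material”. The flask gives 10.1%, 21.1% and 9.22% in that order, with delta best.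

    starting material → target (k = 1.90 × 10⁻⁵ s⁻¹)
    starting material → decomposition product (k = 1.20 × 10⁻⁵ s⁻¹)
    starting material + target → 2 target (k = 0.900 M⁻¹ s⁻¹)
    starting material + protic impurity → quenched substrate (k = 0.260 M⁻¹ s⁻¹)
    target ⇌ isomer of the product (K = 10.0, k = 0.00400 s⁻¹)

In the delta tank, starting material turned into target on target at a standing [starting material] of 0.00335 M, while target and isomer of the product exchanged through a mean stay that I counted from the readings as 6.03 turnovers, and the outlet held 21.4% target beside 80.4% isomer of the product. In alpha the same exchange ran in a closed flask for 25 min, by the same count from the readings 6.03 turnovers, and ended at 9.41% target, and left until 250 min, alpha gave a share of 9.09%.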